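**Retrosynthetic overview**

1. The linker atoms are called Ca (on C8 of chromene A), Cb, Cc (the stereocentre, on C8 of chromene B) and Cd (the methyl). The disconnection is Cc–C8 (chromene B): H is added to Cd and the chromene B aryl to Cc across the terminal Cc=Cd alkene of a chromene A 1-aryl-buta-1,3-diene, by chiral nickel catalysis, the aryl coming from the 8-boronic acid.
2. Enabling feature: Cc is one terminus of the allyl unit Ca–Cb–Cc, whose other terminus Ca is benzylic to the benzene ring of chromene A and flanked by O1 and the 7-OMe of that ring. A π-allyl nickel intermediate should therefore couple at Cc only and release Ca=Cb as E, so one operation sets the bond, the only stereocentre, the alkene geometry and the methyl group.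
3. Both halves come from one compound, 8-bromo-5,7-dimethoxy-2,2-dimethyl-2H-chromene: it is lithiated, formylated and olefinated (diene half), or converted through its Grignard reagent into the boronic acid (boronic acid half).
4. Ring order: the benzene ring is bought as 3,5-dimethoxyphenol; the pyran ring of both chromenes is formed once, before the branch point, by prenal annulation of 2-bromo-3,5-dimethoxyphenol (condensation, then oxa-6π closure); no ring is formed afterwards.

Key step: step 6

Assumption: one enantiomer of the spiro aminophosphine ligand is taken to deliver the (S) centre; a calibration run on this diene settles the choice.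

**Route**

Step 1
Reactants: 1 3,5-dimethoxyphenol
Product: 2 2-bromo-3,5-dimethoxyphenol
Conditions: NBS (1.0 equiv), i-Pr2NH (10 mol %), CH2Cl2, −78 → 0 °C
Reagents that add atoms: N-bromosuccinimide, O=C1CCC(=O)N1Br
Why: Amine-mediated ortho-bromination of a phenol (electrophilic aromatic substitution) should place bromine at C2, between OH and OMe, because the N-bromoamine is delivered by hydrogen bonding to the OH, C4 is flanked by two larger OMe groups and two equivalent ortho sites compete with one para site, while one equivalent of NBS at low temperature limits dibromination.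

Step 2
Reactants: 2 2-bromo-3,5-dimethoxyphenol
Product: 4 8-bromo-5,7-dimethoxy-2,2-dimethyl-2H-chromene, via ortho-quinone methide 3 (not isolated)
Conditions: 3-methylbut-2-enal (2 equiv), ethylenediammonium diacetate (EDDA, 10 mol %), xylene, 140 °C
Reagents that add atoms: 3-methylbut-2-enal, CC(C)=CC=O
Why: Amine-catalysed chromene annulation (condensation of the iminium-activated enal at the only free ortho carbon, loss of water to the ortho-quinone methide 3, oxa-6π electrocyclisation) should close the 2,2-dimethyl-2H-pyran ring, and the bromine that blocks the second ortho position thereby ends at C8 with the methoxy groups at C5 and C7.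

Step 3
Reactants: 4 8-bromo-5,7-dimethoxy-2,2-dimethyl-2H-chromene
Product: 7 5,7-dimethoxy-2,2-dimethyl-2H-chromene-8-carbaldehyde, via aryllithium 5 (not isolated), via lithium hemiaminal alkoxide 6 (not isolated)
Conditions: n-BuLi, THF, −78 °C; DMF, −78 → 0 °C; aq. NH4Cl
Reagents that add atoms: N,N-dimethylformamide, CN(C)C=O
Why: Bromine–lithium exchange followed by formylation with DMF should be clean because the aryllithium is stabilised by two ortho oxygen atoms and the chromene alkene, the methoxy groups and the tetrahedral adduct 6 are inert at −78 °C, the aldehyde being released only on work-up.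

Step 4
Reactants: 7 5,7-dimethoxy-2,2-dimethyl-2H-chromene-8-carbaldehyde
Product: 9 8-[(1E)-buta-1,3-dien-1-yl]-5,7-dimethoxy-2,2-dimethyl-2H-chromene, via lithium beta-oxido phosphonate 8 (not isolated)
Conditions: diethyl allylphosphonate, n-BuLi, THF, −78 °C; 7, HMPA, −78 °C → rt
Reagents that add atoms: diethyl allylphosphonate, C=CCP(=O)(OCC)OCC
Why: Horner–Wadsworth–Emmons-type olefination with α-lithiated diethyl allylphosphonate should give the terminal 1,3-diene, HMPA promoting elimination of lithium diethyl phosphate from adduct 8 with E selectivity for aryl aldehydes, and a minor Z isomer need not be removed because step 6 passes through an allyl intermediate that equilibrates.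

Step 5
Reactants: 4 8-bromo-5,7-dimethoxy-2,2-dimethyl-2H-chromene
Product: 12 (5,7-dimethoxy-2,2-dimethyl-2H-chromen-8-yl)boronic acid, via arylmagnesium bromide 10 (not isolated), via bromomagnesium aryl borate 11 (not isolated)
Conditions: Mg turnings, LiCl, THF, rt → 40 °C; B(OiPr)3, −78 °C → rt; aq. NH4Cl, 0 °C
Reagents that add atoms: triisopropyl borate, CC(C)OB(OC(C)C)OC(C)C; water, O
Why: Direct magnesium insertion into the aryl bromide (Grignard formation, LiCl accelerating the insertion and keeping the hindered electron-rich arylmagnesium bromide 10 in solution) followed by trapping with a trialkyl borate (electrophilic borylation) and near-neutral hydrolysis of the ate complex 11 should give the boronic acid, the chromene alkene and the methoxy groups being inert to the Grignard reagent and the mild work-up avoiding acid- or base-induced protodeboronation of this di-ortho-alkoxy arylboronic acid.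

Step 6
Reactants: 9 8-[(1E)-buta-1,3-dien-1-yl]-5,7-dimethoxy-2,2-dimethyl-2H-chromene; 12 (5,7-dimethoxy-2,2-dimethyl-2H-chromen-8-yl)boronic acid
Product: 13 8-[(1E,3S)-3-(5,7-dimethoxy-2,2-dimethyl-2H-chromen-8-yl)but-1-en-1-yl]-5,7-dimethoxy-2,2-dimethyl-2H-chromene
Conditions: Ni(cod)2 (10 mol %), 7'-[bis(3,5-di-tert-butylphenyl)phosphanyl]-2,2',3,3'-tetrahydro-1,1'-spirobi[inden]-7-amine (12 mol %, of the enantiomeric series that gives (S)-13), 12 (1.5 equiv), MeOH/THF, 40 °C
Reagents that add atoms: none
Why: Zerovalent nickel bearing the chiral aminophosphine binds the terminal alkene of 9, methanol transfers hydrogen to Cd to give a syn-π-allyl nickel methoxide spanning Ca–Cb–Cc, the aryl group of 12 is transmetalated from boron to nickel, and C(sp2)–C(sp3) reductive elimination at Cc releases 13 and the zerovalent catalyst. The closest known reaction type is the nickel-catalysed enantioselective 1,2-Markovnikov hydroarylation of 1-aryl-1,3-dienes with arylboronic acids in alcohol solvents, which gives (E)-1,3-diarylbut-1-enes. No ring is closed in this step. The Cc stereocentre is set under catalyst control: the chiral ligand fixes from which face of the allyl terminus Cc the nickel-bound aryl is delivered, and the ligand enantiomer is chosen to give S. The step needs Cc over Ca regioselectivity and E geometry, which the substrate secures because coupling at Cc keeps Ca=Cb conjugated with the benzene ring of chromene A while O1 and the 7-methoxy group flanking C8 shield Ca, and because the syn-allyl (into which the anti-allyl from any Z diene should isomerise by π–σ–π interconversion) can only open to the E alkene. It also needs chemoselectivity over the two chromene C3=C4 alkenes, which are cis-disubstituted, sit next to the quaternary C2 and give no allyl on hydrometalation, so that only the terminal diene unit should be engaged.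

**Compound list**

1 | 3,5-dimethoxyphenol | COc1cc(O)cc(OC)c1 | starting material
2 | 2-bromo-3,5-dimethoxyphenol | COc1cc(O)c(Br)c(OC)c1 | intermediate
3 | 2-bromo-3,5-dimethoxy-6-(3-methylbut-2-en-1-ylidene)cyclohexa-2,4-dien-1-one (ortho-quinone methide, formed in the flask) | O=C1C(Br)=C(OC)C=C(OC)C1=CC=C(C)C | intermediate
4 | 8-bromo-5,7-dimethoxy-2,2-dimethyl-2H-chromene | Brc1c(OC)cc(OC)c2c1OC(C)(C)C=C2 | intermediate
5 | (5,7-dimethoxy-2,2-dimethyl-2H-chromen-8-yl)lithium (formed in the flask) | [Li]c1c(OC)cc(OC)c2c1OC(C)(C)C=C2 | intermediate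
6 | lithium (dimethylamino)(5,7-dimethoxy-2,2-dimethyl-2H-chromen-8-yl)methanolate (formed in the flask) | [Li]OC(N(C)C)c1c(OC)cc(OC)c2c1OC(C)(C)C=C2 | intermediate
7 | 5,7-dimethoxy-2,2-dimethyl-2H-chromene-8-carbaldehyde | O=Cc1c(OC)cc(OC)c2c1OC(C)(C)C=C2 | intermediate
8 | lithium 2-(diethoxyphosphoryl)-1-(5,7-dimethoxy-2,2-dimethyl-2H-chromen-8-yl)but-3-en-1-olate (diastereomer mixture, formed in the flask) | [Li]OC(C(C=C)P(=O)(OCC)OCC)c1c(OC)cc(OC)c2c1OC(C)(C)C=C2 | intermediate
9 | 8-[(1E)-buta-1,3-dien-1-yl]-5,7-dimethoxy-2,2-dimethyl-2H-chromene | C=C/C=C/c1c(OC)cc(OC)c2c1OC(C)(C)C=C2 | intermediate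
10 | (5,7-dimethoxy-2,2-dimethyl-2H-chromen-8-yl)magnesium bromide (formed in the flask) | Br[Mg]c1c(OC)cc(OC)c2c1OC(C)(C)C=C2 | intermediate
11 | bromomagnesium (5,7-dimethoxy-2,2-dimethyl-2H-chromen-8-yl)tri(propan-2-yloxy)borate (formed in the flask) | [Mg+2].[Br-].CC(C)O[B-](OC(C)C)(OC(C)C)c1c(OC)cc(OC)c2c1OC(C)(C)C=C2 | intermediate
12 | (5,7-dimethoxy-2,2-dimethyl-2H-chromen-8-yl)boronic acid | OB(O)c1c(OC)cc(OC)c2c1OC(C)(C)C=C2 | intermediate
13 | 8-[(1E,3S)-3-(5,7-dimethoxy-2,2-dimethyl-2H-chromen-8-yl)but-1-en-1-yl]-5,7-dimethoxy-2,2-dimethyl-2H-chromene | COc1cc(OC)c(/C=C/[C@H](C)c2c(OC)cc(OC)c3c2OC(C)(C)C=C3)c2c1C=CC(C)(C)O2 | target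

**Count**

Total step count: 6. Longest linear sequence: 5 steps (steps 1, 2, 3, 4 and 6, from 3,5-dimethoxyphenol).

**Steps most likely to fail, with fallbacks**

Step 6. Protodeboronation of the di-ortho-alkoxy boronic acid in methanol may outrun transmetalation. The reductive elimination joining two doubly ortho-substituted partners may be slow enough for the diene to oligomerise on zerovalent nickel. Facial selectivity may also be lower than on unhindered dienes.

The fallback makes the same Cc–C8 bond by auxiliary-controlled conjugate addition; it sets out from bromide 4 and returns at target 13. (R)-4-Phenyloxazolidin-2-one is N-acylated with (E)-but-2-enoyl chloride (Et3N, DMAP cat., CH2Cl2, 0 °C) to the imide (R)-3-[(E)-but-2-enoyl]-4-phenyloxazolidin-2-one F1. Bromide 4 is converted with Mg turnings and LiCl in THF, as in step 5, into the Grignard reagent 10. With CuBr·SMe2 (THF/Me2S, −40 → −10 °C; aq. NH4Cl), 10 should add to F1 on the face anti to the phenyl group of the magnesium-chelated s-cis imide, which should give the adduct (R)-3-[(S)-3-(5,7-dimethoxy-2,2-dimethyl-2H-chromen-8-yl)butanoyl]-4-phenyloxazolidin-2-one F2. LiBH4 (THF, MeOH, 0 °C) should release the alcohol (S)-3-(5,7-dimethoxy-2,2-dimethyl-2H-chromen-8-yl)butan-1-ol F3 together with the auxiliary. Dess–Martin periodinane (NaHCO3, CH2Cl2) should give the aldehyde (S)-3-(5,7-dimethoxy-2,2-dimethyl-2H-chromen-8-yl)butanal F4. Aryllithium 5, generated from a second portion of 4 as in step 3 (n-BuLi, THF, −78 °C), should add to F4 and, after aq. NH4Cl, give the carbinol (3S)-1,3-bis(5,7-dimethoxy-2,2-dimethyl-2H-chromen-8-yl)butan-1-ol F5 as a mixture of epimers at the carbinol carbon. MsCl and Et3N (CH2Cl2, 0 °C → rt) should convert F5 into the mesylate (3S)-1,3-bis(5,7-dimethoxy-2,2-dimethyl-2H-chromen-8-yl)butyl methanesulfonate F6. F6 is expected to ionise at the carbon benzylic to chromene A and lose a proton, giving the conjugated E alkene, that is 13; Cc is not touched.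

Step 1. Competing attack at C4 and dibromination may give an isomer mixture that is hard to separate.

The fallback fixes the position by directed ortho-metalation; it sets out from phenol 1 and returns at bromophenol 2. Phenol 1 is carbamoylated (ClC(O)NEt2, NaH, THF) to the carbamate 3,5-dimethoxyphenyl N,N-diethylcarbamate F7. s-BuLi/TMEDA (THF, −78 °C) should deprotonate F7 between the carbamate and the neighbouring OMe, giving the aryllithium [2-(diethylcarbamoyloxy)-4,6-dimethoxyphenyl]lithium F8. 1,2-Dibromotetrachloroethane should brominate F8 at −78 °C to the bromocarbamate 2-bromo-3,5-dimethoxyphenyl N,N-diethylcarbamate F9. NaOH (EtOH/H2O, reflux), then acidification, should cleave F9 to 2.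

Step 4. Attack of the allylphosphonate anion through its γ carbon, incomplete elimination of the adduct, and oligomerisation of the electron-rich diene during elimination or isolation may erode the material.

The fallback replaces olefination by addition and elimination; it sets out from aldehyde 7 and returns at diene 9. Allylmagnesium bromide (THF, −78 °C) should give the homoallylic alcohol 1-(5,7-dimethoxy-2,2-dimethyl-2H-chromen-8-yl)but-3-en-1-ol F10. MsCl and Et3N (CH2Cl2, 0 °C) should form the mesylate 1-(5,7-dimethoxy-2,2-dimethyl-2H-chromen-8-yl)but-3-en-1-yl methanesulfonate F11. DBU should eliminate F11 to the conjugated diene 9 under non-acidic conditions.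

Further compounds
F1 | step 6 | (R)-3-[(E)-but-2-enoyl]-4-phenyloxazolidin-2-one | C/C=C/C(=O)N1[C@H](c2ccccc2)COC1=O
F2 | step 6 | (R)-3-[(S)-3-(5,7-dimethoxy-2,2-dimethyl-2H-chromen-8-yl)butanoyl]-4-phenyloxazolidin-2-one | O=C(C[C@H](C)c1c(OC)cc(OC)c2c1OC(C)(C)C=C2)N1[C@H](c2ccccc2)COC1=O
F3 | step 6 | (S)-3-(5,7-dimethoxy-2,2-dimethyl-2H-chromen-8-yl)butan-1-ol | OCC[C@H](C)c1c(OC)cc(OC)c2c1OC(C)(C)C=C2
F4 | step 6 | (S)-3-(5,7-dimethoxy-2,2-dimethyl-2H-chromen-8-yl)butanal | O=CC[C@H](C)c1c(OC)cc(OC)c2c1OC(C)(C)C=C2
F5 | step 6 | (3S)-1,3-bis(5,7-dimethoxy-2,2-dimethyl-2H-chromen-8-yl)butan-1-ol (both epimers at C1) | OC(C[C@H](C)c1c(OC)cc(OC)c2c1OC(C)(C)C=C2)c1c(OC)cc(OC)c2c1OC(C)(C)C=C2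
F6 | step 6 | (3S)-1,3-bis(5,7-dimethoxy-2,2-dimethyl-2H-chromen-8-yl)butyl methanesulfonate (both epimers at C1) | CS(=O)(=O)OC(C[C@H](C)c1c(OC)cc(OC)c2c1OC(C)(C)C=C2)c1c(OC)cc(OC)c2c1OC(C)(C)C=C2
F7 | step 1 | 3,5-dimethoxyphenyl N,N-diethylcarbamate | CCN(CC)C(=O)Oc1cc(OC)cc(OC)c1
F8 | step 1 | [2-(diethylcarbamoyloxy)-4,6-dimethoxyphenyl]lithium | CCN(CC)C(=O)Oc1cc(OC)cc(OC)c1[Li]
F9 | step 1 | 2-bromo-3,5-dimethoxyphenyl N,N-diethylcarbamate | CCN(CC)C(=O)Oc1cc(OC)cc(OC)c1Br
F10 | step 4 | 1-(5,7-dimethoxy-2,2-dimethyl-2H-chromen-8-yl)but-3-en-1-ol | OC(CC=C)c1c(OC)cc(OC)c2c1OC(C)(C)C=C2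
F11 | step 4 | 1-(5,7-dimethoxy-2,2-dimethyl-2H-chromen-8-yl)but-3-en-1-yl methanesulfonate | CS(=O)(=O)OC(CC=C)c1c(OC)cc(OC)c2c1OC(C)(C)C=C2
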